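**Retrosynthetic overview**
- Target ⇒ open the O1–C2 bond of the dihydrofuran: an achiral (Z)-2-(2-hydroxyaryl)-3-(4-hydroxy-3,5-dimethoxyphenyl)allyl alcohol (a 4-hydroxystilbene). In the forward direction a catalytic C–O ring closure through its p-quinone methide tautomer sets C3 and C2 together.
- Stilbene allyl alcohol ⇒ aryl–vinyl bond: the ortho-iodophenol from methyl dihydroferulate plus an (E)-2-stannyl cinnamyl alcohol, made in the flask by hydrostannation of an aryl propargyl alcohol.
- Aryl propargyl alcohol ⇒ 4-bromo-2,6-dimethoxyphenol + propargyl alcohol (Sonogashira); iodophenol ⇒ methyl dihydroferulate (ortho-iodination).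
- Ring order: both benzene rings are bought; the only ring made is the dihydrofuran, last, by C–O bond formation. No protecting groups.

Assumptions: 1 and 3 are bought as catalogue chemicals; the sense of induction in step 4 is not assigned in advance, and the first run shows which pseudoenantiomer of the catalyst is needed.

**Step 1**
Reactants: 1 methyl 3-(4-hydroxy-3-methoxyphenyl)propanoate
Product: 2 methyl 3-(4-hydroxy-3-iodo-5-methoxyphenyl)propanoate
Conditions: NIS (1.05 equiv), TsOH·H2O (10 mol%), MeCN, 0 °C to rt, 3 h
Reagents that add atoms: N-iodosuccinimide, O=C1CCC(=O)N1I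
Why: Electrophilic aromatic iodination (SEAr) in which the free phenol directs to its only open ortho position because the para position carries the side chain (the selectivity that turns vanillin into 5-iodovanillin), the ester being inert; no stereocentre is formed.

**Step 2**
Reactants: 3 4-bromo-2,6-dimethoxyphenol; 4 prop-2-yn-1-ol
Product: 5 3-(4-hydroxy-3,5-dimethoxyphenyl)prop-2-yn-1-ol
Conditions: PdCl2(MeCN)2 (2 mol%), XPhos (6 mol%), Cs2CO3 (2.6 equiv), MeCN, 75 °C, slow addition of 4 (1.5 equiv)
Reagents that add atoms: none
Why: Copper-free Sonogashira coupling in which XPhos-ligated zerovalent palladium inserts into the electron-rich C–Br bond even with the phenol ionised, while the absence of copper and the slow alkyne addition suppress Glaser dimerisation and the carbonate base leaves the primary alcohol untouched; no stereocentre is formed.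

**Step 3**
Reactants: 5 3-(4-hydroxy-3,5-dimethoxyphenyl)prop-2-yn-1-ol; 2 methyl 3-(4-hydroxy-3-iodo-5-methoxyphenyl)propanoate
Product: 7 methyl 3-{4-hydroxy-3-[(1Z)-3-hydroxy-1-(4-hydroxy-3,5-dimethoxyphenyl)prop-1-en-2-yl]-5-methoxyphenyl}propanoate, via vinylstannane 6 (not isolated)
Conditions: Bu3SnH (1.1 equiv, slow addition), PdCl2(PPh3)2 (2 mol%), THF, 0 °C; then 2 (0.85 equiv), Pd2(dba)3 (2.5 mol%), AsPh3 (20 mol%), CuI (20 mol%), DMF, 45 °C
Reagents that add atoms: none
Why: Palladium-catalysed syn-hydrostannation followed in the same flask by a base-free Stille coupling: hydride goes to the alkyne carbon bearing the donor arene and tin to the carbon next to CH2OH (the propargylic oxygen and the electron-rich ring should polarise the triple bond in the same sense), giving the (E)-stannane 6, and the CuI/AsPh3-accelerated coupling replaces tin by ring A with retention to give the (Z)-alkene 7, whose geometry is erased in step 4 in any case.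

**Step 4**
Reactants: 7 methyl 3-{4-hydroxy-3-[(1Z)-3-hydroxy-1-(4-hydroxy-3,5-dimethoxyphenyl)prop-1-en-2-yl]-5-methoxyphenyl}propanoate
Product: 9 methyl 3-[(2S,3R)-2-(4-hydroxy-3,5-dimethoxyphenyl)-3-(hydroxymethyl)-7-methoxy-2,3-dihydro-1-benzofuran-5-yl]propanoate, via p-quinone methide 8 (not isolated)
Conditions: quinine- or quinidine-derived squaramide catalyst [3,5-(CF3)2C6H3NH-squaramide of the 9-amino-9-deoxy-epi-alkaloid] (10 mol%, the pseudoenantiomer giving (2S,3R)-9), CH2Cl2/toluene 1:1 (0.05 M), 30 °C, argon, dark; filtered through a short silica plug at ca. 90% conversion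
Reagents that add atoms: none
Why: Proposed new method: catalytic enantioselective cycloisomerisation of a 2-(2-hydroxyaryl)-4′-hydroxystilbene, in which the quinuclidine nitrogen deprotonates the 4-hydroxy-3,5-dimethoxyphenyl group, the squaramide holds the phenoxide, and the chiral ammonium returns the proton to the vinylogous carbon (the future C3) on one face to give the (R)-p-quinone methide 8, whose exocyclic carbon is then attacked 5-exo by the neighbouring ring A phenol (general-base assisted by the same amine) anti to the CH2OH arm, so that C2 becomes S and trans to C3 (a cis product re-opens and equilibrates to trans; if 8 returns to 7 faster than it closes, the catalyst selects the (R)-quinone methide in the C–O bond-forming step instead); the estimated cost of the tautomerisation (roughly 6–9 kcal/mol) is repaid by ring closure (roughly −3 kcal/mol overall), the reaction is an isomerisation, and no acid is present that could ionise the allylic alcohol; the closest known reaction types are squaramide- or phosphoric-acid-catalysed asymmetric 1,6-additions to p-quinone methides, the asymmetric chalcone-to-flavanone oxa-Michael cyclisation, and the enzymatic hydration of 4-hydroxystyrenes through quinone methides.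

**Compound list**
1 | methyl 3-(4-hydroxy-3-methoxyphenyl)propanoate (methyl dihydroferulate) | COC(=O)CCc1ccc(O)c(OC)c1 | starting material
2 | methyl 3-(4-hydroxy-3-iodo-5-methoxyphenyl)propanoate | COC(=O)CCc1cc(I)c(O)c(OC)c1 | intermediate
3 | 4-bromo-2,6-dimethoxyphenol | COc1cc(Br)cc(OC)c1O | starting material
4 | prop-2-yn-1-ol (propargyl alcohol) | OCC#C | starting material
5 | 3-(4-hydroxy-3,5-dimethoxyphenyl)prop-2-yn-1-ol | OCC#Cc1cc(OC)c(O)c(OC)c1 | intermediate
6 | (E)-3-(4-hydroxy-3,5-dimethoxyphenyl)-2-(tributylstannyl)prop-2-en-1-ol | CCCC[Sn](CCCC)(CCCC)/C(CO)=C/c1cc(OC)c(O)c(OC)c1 | intermediate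
7 | methyl 3-{4-hydroxy-3-[(1Z)-3-hydroxy-1-(4-hydroxy-3,5-dimethoxyphenyl)prop-1-en-2-yl]-5-methoxyphenyl}propanoate | COC(=O)CCc1cc(OC)c(O)c(c1)/C(CO)=C/c1cc(OC)c(O)c(OC)c1 | intermediate
8 | methyl 3-{3-[(2R)-1-(3,5-dimethoxy-4-oxocyclohexa-2,5-dien-1-ylidene)-3-hydroxypropan-2-yl]-4-hydroxy-5-methoxyphenyl}propanoate | COC(=O)CCc1cc(OC)c(O)c(c1)[C@H](CO)C=C1C=C(OC)C(=O)C(OC)=C1 | intermediate
9 | methyl 3-[(2S,3R)-2-(4-hydroxy-3,5-dimethoxyphenyl)-3-(hydroxymethyl)-7-methoxy-2,3-dihydro-1-benzofuran-5-yl]propanoate | COC(=O)CCc1cc(OC)c2c(c1)[C@H](CO)[C@@H](c1cc(OC)c(O)c(OC)c1)O2 | target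

**Total step count:** 4.
**Longest linear sequence:** 3 steps (1 → 2 → 7 → 9, or 3 → 5 → 7 → 9).

**Steps most likely to fail, in this order**

First, the cycloisomerisation of step 4, the proposed new method. The tautomerisation may be slow. An uncatalysed or adventitious-base closure would give racemic 9, so 7 is kept cold and base-free until use. The ring A phenol can open a competing o-quinone methide channel that isomerises the allylic alcohol to an aldehyde/lactol. The ee erodes if the mixture is left to reach equilibrium. The fallback uses known chemistry, sets out from 7 and comes back at 9 (through 8). Hydroxyl-directed Noyori hydrogenation of the allylic alcohol with Ru(OAc)2[BINAP] (whichever enantiomer delivers the (R)-alcohol), H2 (50 bar), MeOH, gives methyl 3-{4-hydroxy-3-[(2R)-1-hydroxy-3-(4-hydroxy-3,5-dimethoxyphenyl)propan-2-yl]-5-methoxyphenyl}propanoate F5. Ag2O (1.2 equiv, CH2Cl2, rt, dark) then dehydrogenates the 4-alkyl-2,6-dimethoxyphenol to quinone methide 8, which closes to trans-9 as in the biomimetic phenylcoumaran syntheses. The point to watch there is competing oxidation of the ring A phenol.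

Second, the one-flask hydrostannation/Stille coupling of step 3. The stannane is α-branched and the iodide is ortho-substituted and electron-rich, so protodestannylation or hydrodeiodination by residual tin hydride may outrun the coupling. The fallback sets out from 6 (now isolated) and 2 and comes back at 7, with the polarity of the coupling reversed. I2 (CH2Cl2, 0 °C) converts 6 with retention into (E)-3-(4-hydroxy-3,5-dimethoxyphenyl)-2-iodoprop-2-en-1-ol F3. Miyaura borylation of 2 (B2pin2, PdCl2(dppf), KOAc, dioxane, 85 °C) gives methyl 3-[4-hydroxy-3-methoxy-5-(4,4,5,5-tetramethyl-1,3,2-dioxaborolan-2-yl)phenyl]propanoate F4. Suzuki–Miyaura coupling of F3 with F4 (PdCl2(dppf), K3PO4, dioxane/H2O, 50 °C) delivers 7.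

Third, the Sonogashira coupling of step 2. Oxidative addition into the phenoxide-substituted bromide may be too slow and propargyl alcohol may oligomerise. The fallback sets out from 3 and comes back at 5, giving up the protecting-group-free coupling. Ac2O/pyridine gives 4-bromo-2,6-dimethoxyphenyl acetate F1, a neutral and less electron-rich bromide. It undergoes the classical PdCl2(PPh3)2/CuI/Et3N coupling with 4 to give 4-(3-hydroxyprop-1-yn-1-yl)-2,6-dimethoxyphenyl acetate F2. K2CO3/MeOH (0 °C) removes the acetate to give 5.

**Further compounds**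
F1 | step 2 | 4-bromo-2,6-dimethoxyphenyl acetate | CC(=O)Oc1c(OC)cc(Br)cc1OC
F2 | step 2 | 4-(3-hydroxyprop-1-yn-1-yl)-2,6-dimethoxyphenyl acetate | CC(=O)Oc1c(OC)cc(C#CCO)cc1OC
F3 | step 3 | (E)-3-(4-hydroxy-3,5-dimethoxyphenyl)-2-iodoprop-2-en-1-ol | I/C(CO)=C/c1cc(OC)c(O)c(OC)c1
F4 | step 3 | methyl 3-[4-hydroxy-3-methoxy-5-(4,4,5,5-tetramethyl-1,3,2-dioxaborolan-2-yl)phenyl]propanoate | COC(=O)CCc1cc(OC)c(O)c(c1)B1OC(C)(C)C(C)(C)O1
F5 | step 4 | methyl 3-{4-hydroxy-3-[(2R)-1-hydroxy-3-(4-hydroxy-3,5-dimethoxyphenyl)propan-2-yl]-5-methoxyphenyl}propanoate | COC(=O)CCc1cc(OC)c(O)c(c1)[C@H](CO)Cc1cc(OC)c(O)c(OC)c1
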